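## Analysis of the target

Kanzonol T is an isoflavone: a 4H-chromen-4-one (benzo ring A fused to pyranone ring C) that carries at C3 a 2,2-dimethyl-2H-chromene (ring B with its fused pyran, ring D). The two halves are joined through chromene C6, so the free 2′-hydroxyl is the chromene C5 oxygen. Ring A is a phloroglucinol: O1 on C8a, hydroxyls on C5 and C7, the 3-hydroxy-3-methylbutyl chain on C6 and hydrogen on C8. There is no stereocenter, so the problem is one of connectivity and functional-group tolerance only. The sensitive groups are the tertiary alcohol, which lies between two phenols and closes to a dimethylchroman (or dehydrates) once its carbocation forms; the styrene-like C3=C4 bond of ring D (acid, electrophilic oxidants, hydrogenation); and C2 of the isoflavone, which hard nucleophiles attack with ring opening. The hard part is to put the chain on C6 and not on C8 of a ring whose three oxygens are nearly equivalent. The strategy rests on the fact that C4a, C5, C6, C7, C8 and C8a alternate like a folded poly-β-carbonyl chain, with C6 the carbon between two former carbonyl carbons (C5 and C7) and the C8a oxygen identical with O1. If ring C exists first as a monocyclic 4-pyranone, O1 is fixed and the remaining chain C8–C7–C6–C5 can fold back onto the pyranone in one way only.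

## Retrosynthetic reasoning

**29 back to 26 (protecting groups).** The last two operations remove the aryl acetal and the tertiary silyl ether. They are taken off separately: the acetal of 26 by silyl transfer instead of protic acid, giving 28, and then the silyl ether by fluoride, giving 29. Protic acid strong enough to hydrolyse the aryl acetal could ionize the tertiary carbinol next to the ring A phenols. Keeping that oxygen silylated until the end, and freeing it without ever forming a cation there, avoids chroman formation.

**26 back to 24 (C4a–C5, the key disconnection).** Cutting C4a–C5 turns C5 into an ester carbon and leaves O1 inside a stable 4-pyranone, giving β-keto ester 24. Of the six ring A bonds this is the one whose formation needs only base and loses only the alkoxy group of the ester. It also settles the regiochemistry, because the side chain sits on the carbon between the ketone and the ester and must therefore become C6. The forward step has to acylate pyranone C3 with the ester and enolize the product to the arene.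

**24 back to 15 and 21 (C6–C7).** The ketone carbon is separated from its α-carbon: acid 15 is the acyl donor and malonate half-ester salt 21 the nucleophile in a decarboxylative Claisen condensation. This is convergent, brings in the side chain with the malonate, runs under neutral conditions, and avoids alkylating a β-keto ester that would cyclize too early.

**15 back to 13 (C7–C8).** The carboxyl carbon is removed from the lateral position; forward, the 2-methyl group of 13 is deprotonated to dienolate 14 and carboxylated. The methyl group is the only acidic site of 13.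

**13 back to 8 and 12 (C3–C1′).** The aryl–pyranone bond is cut to boronate 8 and triflate 12, to be joined by cross-coupling. Building the pyranone de novo around an arylacetyl unit was not chosen, because it needs a carboxylate blocking group at the pyranone 3-position. Its removal has no enol pathway and calls for heat or strong acid, which the acetal and the chromene would not survive. The coupling joins two simple rings made independently.

**8 back to 1 and 2.** Boron is placed on 6 by directed metalation through aryllithium 7, so the acetal serves as protecting and directing group. Ether 6 comes from phenol 5, and 5 from dehydrogenation of enone 3 through selenide 4. Enone 3 is the condensation product of 1 and 2; because 1 is symmetric, the fusion of ring D cannot give isomers, unlike chromenylation of a resorcinol.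

**12 back to 9.** Triflate 12 comes from hydroxypyranone 11, and 11 from kojic acid 9 by deoxygenation of the hydroxymethyl group through chloride 10.

**21 back to 16 and 19.** Salt 21 is the mono-saponification product of malonate 20, which comes from alkylation of 19 with tosylate 18. Tosylate 18 is made from diol 16 through 17; the tertiary hydroxyl is silylated before the alkylation because its alkoxide would otherwise lactonize onto a malonate ester.

## Alternatives that were turned down

**Alternative 1:** Ring A is taken apart into a four-carbon cyclobutenone A2 and a two-carbon siloxyalkyne A3. In the forward step, heating A2 with A3 opens the cyclobutenone to a vinylketene, which adds to the alkyne; the new cyclobutenone opens again and closes by a six-electron electrocyclization to phenol A1.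
- For: three ring bonds form in one reagent-free step, and the single free phenol of A1 lies para to the chain. The C6 placement is thus also decided by connectivity; on this point the alternative is as strong as the chosen route, and it forms more bonds in its key step.
- Against: A1 is ring A only. Ring C and the aryl–C3 bond still have to be made by ortho-acylation of a phenol carrying two acid-labile silyl ethers, one-carbon insertion and closure. The ethyl ether on a future 5- or 7-oxygen must finally be cleaved by a boron halide or a thiolate, which the tertiary alcohol and the chromene tolerate poorly. A2 itself needs a ketene–alkoxyalkyne cycloaddition.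
- Comparison: the chosen route makes only one ring bond in its key step, but rings C, B and D are already in place, and only deprotection follows.

**Alternative 2:** The O1–C2 bond of ring C and the O–CMe2 bond of ring D are cut, leading back to open precursor A5 with an α-aryl enone and a prenyl group. In the forward step a divalent palladium carboxylate under an oxygen atmosphere adds the ring A phenol to the enone terminus and the ring B phenol to the prenyl group, each followed by β-hydride elimination, giving A4.
- For: two heterocycles form in one operation, the carbon skeleton comes from simple carbonyl chemistry, and the tertiary alcohol can stay free. In rings formed per step and in late convergence this alternative is stronger.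
- Against: the reaction does not decide which ring A phenol attacks. A5 must be made with the 5- and 7-oxygens protected and only the oxygen para to the chain free, so the regiochemical problem moves to differentiating three phloroglucinol oxygens. The prenyl phenol can also close 5-exo to an isopropenyl dihydrobenzofuran. The α-aryl vinyl ketone is prone to polymerize. Three acetals must be removed at the end beside the tertiary alcohol.
- Comparison: the chosen route fixes C6 by the order of atoms in the chain and makes the chromene early on a simple ring.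

**Alternative 3:** The C3–C4 bond of ring C is cut while ring B is carried as a tetrahydrochromenone, leading back to aldehyde A7. In the forward step a thiazolium-derived N-heterocyclic carbene converts the aldehyde into an acyl anion equivalent that adds to the β-carbon of the exocyclic enone, closing the chroman-4-one A6 as a diastereomer mixture.
- For: the aryl–C3 bond forms without any organometallic reagent, and ring B needs no protecting group because its 2′-oxygen appears as a ketone. In protecting-group economy on ring B it is stronger.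
- Against: the aldehyde is flanked by two ortho oxygen substituents, and the enone is part of a vinylogous ester and a weak acceptor. A6 lies two oxidation levels below the target, so ring C and ring B must both be dehydrogenated in the presence of the oxidizable chromene and an electron-rich ring A. The ring A aldehyde again needs differentiated phloroglucinol oxygens.
- Comparison: the chosen key step reaches the aromatic oxidation level directly by loss of methanol, and no oxidant is needed after it.

Key step: step 15

Remark on the chemistry: the target has no stereocenter. Compounds 4, 21, 23, 24 and 25 carry stereocenters that form without control (racemic or diastereomer mixtures) and are erased later.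

## Route

**Step 1**
Reactants: 1 cyclohexane-1,3-dione; 2 3-methylbut-2-enal
Product: 3 2,2-dimethyl-7,8-dihydro-2H-chromen-5(6H)-one
Conditions: ethylenediammonium diacetate (10 mol %), MeOH, rt
Reagents that add atoms: none
Why: Knoevenagel condensation gives a 1-oxatriene that closes by 6π-oxa-electrocyclization (formal 3+3 annulation). The dione is symmetric, so only one 2H-pyran can form.

**Step 2**
Reactants: 3 2,2-dimethyl-7,8-dihydro-2H-chromen-5(6H)-one
Product: 5 2,2-dimethyl-2H-chromen-5-ol, via α-phenylselanyl ketone 4 (not isolated)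
Conditions: LiN(iPr)2, THF, −78 °C; PhSeBr, −78 °C; then pyridine, 30% H2O2, CH2Cl2, 0 °C → rt
Reagents that add atoms: none
Why: Kinetic α′-deprotonation of the vinylogous ester at C6 and selenenylation give 4; oxidation to the selenoxide, syn-elimination and tautomerization of the cross-conjugated dienone should give the phenol (selenoxide elimination with aromatization). Pyridine buffers the peroxide so that the chromene double bond is not epoxidized.

**Step 3**
Reactants: 5 2,2-dimethyl-2H-chromen-5-ol
Product: 6 5-(methoxymethoxy)-2,2-dimethyl-2H-chromene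
Conditions: MOMCl, iPr2NEt, CH2Cl2, 0 °C → rt
Reagents that add atoms: chloromethyl methyl ether, COCCl
Why: O-alkylation of the phenol with the chloromethyl ether (Williamson-type acetal formation). The acetal is chosen because it is the directing group of step 4.

**Step 4**
Reactants: 6 5-(methoxymethoxy)-2,2-dimethyl-2H-chromene
Product: 8 2-[5-(methoxymethoxy)-2,2-dimethyl-2H-chromen-6-yl]-4,4,5,5-tetramethyl-1,3,2-dioxaborolane, via 6-lithio chromene 7 (not isolated)
Conditions: n-BuLi, TMEDA, THF, −20 → 0 °C; then 2-isopropoxy-4,4,5,5-tetramethyl-1,3,2-dioxaborolane, −78 °C → rt; aq. NH4Cl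
Reagents that add atoms: 2-isopropoxy-4,4,5,5-tetramethyl-1,3,2-dioxaborolane, CC(C)OB1OC(C)(C)C(C)(C)O1
Why: Directed ortho-metalation; the chelating acetal directs lithium to C6, its only free ortho position, while C8 is flanked only by the weaker ring ether. The aryllithium is trapped by the borate ester.

**Step 5**
Reactants: 9 kojic acid (5-hydroxy-2-(hydroxymethyl)-4H-pyran-4-one)
Product: 10 2-(chloromethyl)-5-hydroxy-4H-pyran-4-one
Conditions: SOCl2 (neat), rt
Reagents that add atoms: thionyl chloride, O=S(Cl)Cl
Why: Chlorodehydroxylation of the primary, allylic-type alcohol through its chlorosulfite. The enolic 5-hydroxyl is not displaced.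

**Step 6**
Reactants: 10 2-(chloromethyl)-5-hydroxy-4H-pyran-4-one
Product: 11 5-hydroxy-2-methyl-4H-pyran-4-one
Conditions: Zn dust, conc. HCl, H2O, 70 °C
Reagents that add atoms: none
Why: Dissolving-metal reduction of the activated (vinylogous α-halo ketone) C–Cl bond. The pyranone ring is stable to aqueous acid.

**Step 7**
Reactants: 11 5-hydroxy-2-methyl-4H-pyran-4-one
Product: 12 6-methyl-4-oxo-4H-pyran-3-yl trifluoromethanesulfonate
Conditions: PhNTf2, Et3N, CH2Cl2, 0 °C → rt
Reagents that add atoms: N-phenylbis(trifluoromethanesulfonimide), O=S(=O)(N(c1ccccc1)S(=O)(=O)C(F)(F)F)C(F)(F)F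
Why: O-sulfonylation of the acidic enolic hydroxyl. The mild triflimide is used instead of triflic anhydride so that the pyranone carbonyl is not triflated to a pyrylium salt.

**Step 8**
Reactants: 8 2-[5-(methoxymethoxy)-2,2-dimethyl-2H-chromen-6-yl]-4,4,5,5-tetramethyl-1,3,2-dioxaborolane; 12 6-methyl-4-oxo-4H-pyran-3-yl trifluoromethanesulfonate
Product: 13 5-[5-(methoxymethoxy)-2,2-dimethyl-2H-chromen-6-yl]-2-methyl-4H-pyran-4-one
Conditions: PdCl2(dppf) (5 mol %), K3PO4, 1,4-dioxane/H2O (10:1), 70 °C
Reagents that add atoms: none
Why: Suzuki–Miyaura coupling; the α-triflyloxy enone undergoes fast oxidative addition to zerovalent palladium, and the electron-rich boronate transmetalates readily. Phosphate and little water spare the triflate and the pyranone.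

**Step 9**
Reactants: 13 5-[5-(methoxymethoxy)-2,2-dimethyl-2H-chromen-6-yl]-2-methyl-4H-pyran-4-one
Product: 15 2-{5-[5-(methoxymethoxy)-2,2-dimethyl-2H-chromen-6-yl]-4-oxo-4H-pyran-2-yl}acetic acid, via lithium dienolate 14 (not isolated)
Conditions: LiN(SiMe3)2 (2.2 equiv), THF, −78 °C; CO2 (g), −78 → −20 °C; cold dilute HCl to pH 3; used without storage
Reagents that add atoms: carbon dioxide, O=C=O
Why: Lateral deprotonation of the 2-methyl group gives the extended enolate, which reacts with an external electrophile at the exocyclic carbon because this keeps the pyranone conjugated (vinylogous enolate carboxylation). The second equivalent of base covers the more acidic product.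

**Step 10**
Reactants: 16 3-methylbutane-1,3-diol
Product: 17 3-hydroxy-3-methylbutyl 4-methylbenzenesulfonate
Conditions: TsCl (1.05 equiv), Et3N, DMAP (cat.), CH2Cl2, 0 °C
Reagents that add atoms: 4-methylbenzenesulfonyl chloride, Cc1ccc(cc1)S(=O)(=O)Cl
Why: Selective sulfonylation of the primary hydroxyl; the tertiary hydroxyl is too hindered to react under these conditions.

**Step 11**
Reactants: 17 3-hydroxy-3-methylbutyl 4-methylbenzenesulfonate
Product: 18 3-methyl-3-(triethylsilyloxy)butyl 4-methylbenzenesulfonate
Conditions: Et3SiOTf, 2,6-lutidine, CH2Cl2, −78 → 0 °C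
Reagents that add atoms: triethylsilyl trifluoromethanesulfonate, CC[Si](CC)(CC)OS(=O)(=O)C(F)(F)F
Why: Silylation of a tertiary alcohol needs the silyl triflate. The hindered base does not displace the tosylate.

**Step 12**
Reactants: 18 3-methyl-3-(triethylsilyloxy)butyl 4-methylbenzenesulfonate; 19 dimethyl malonate
Product: 20 dimethyl 2-[3-methyl-3-(triethylsilyloxy)butyl]propanedioate
Conditions: 19 (2 equiv), NaH, THF/DMF, 0 °C; then 18, NaI (cat.), 60 °C
Reagents that add atoms: none
Why: Malonic ester alkylation (SN2) at a primary tosylate with iodide catalysis. Excess malonate limits dialkylation.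

**Step 13**
Reactants: 20 dimethyl 2-[3-methyl-3-(triethylsilyloxy)butyl]propanedioate
Product: 21 potassium 3-methoxy-2-[3-methyl-3-(triethylsilyloxy)butyl]-3-oxopropanoate (racemic)
Conditions: KOH (1.0 equiv), MeOH, 0 °C → rt; evaporate, dry
Reagents that add atoms: potassium hydroxide, [K+].[OH-]
Why: Mono-saponification; the first carboxylate deactivates the second ester toward hydroxide. Isolating the salt avoids any acid near the silyl ether.

**Step 14**
Reactants: 15 2-{5-[5-(methoxymethoxy)-2,2-dimethyl-2H-chromen-6-yl]-4-oxo-4H-pyran-2-yl}acetic acid; 21 potassium 3-methoxy-2-[3-methyl-3-(triethylsilyloxy)butyl]-3-oxopropanoate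
Product: 24 methyl 4-{5-[5-(methoxymethoxy)-2,2-dimethyl-2H-chromen-6-yl]-4-oxo-4H-pyran-2-yl}-2-[3-methyl-3-(triethylsilyloxy)butyl]-3-oxobutanoate (racemic), via acylimidazole 22 (not isolated), via acylmalonate half-ester 23 (not isolated)
Conditions: 15, 1,1′-carbonyldiimidazole, THF, 0 °C → rt; then 21, MgCl2, Et3N, MeCN, rt → 40 °C; cold dilute HCl to pH 4
Reagents that add atoms: none
Why: Masamune–Brooks-type decarboxylative Claisen condensation; the magnesium enolate of the malonate half-ester is C-acylated by the acylimidazole and the adduct loses CO2 to give the β-keto ester. The neutral conditions avoid an acid chloride with acidic α-hydrogens, and the product stays protected as its magnesium chelate.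

**Step 15**
Reactants: 24 methyl 4-{5-[5-(methoxymethoxy)-2,2-dimethyl-2H-chromen-6-yl]-4-oxo-4H-pyran-2-yl}-2-[3-methyl-3-(triethylsilyloxy)butyl]-3-oxobutanoate
Product: 26 5,7-dihydroxy-3-[5-(methoxymethoxy)-2,2-dimethyl-2H-chromen-6-yl]-6-[3-methyl-3-(triethylsilyloxy)butyl]-4H-chromen-4-one, via ring-closed trione 25 (not isolated)
Conditions: DBU (3 equiv), THF, 25 → 55 °C; aq. NaH2PO4
Reagents that add atoms: none
Why: DBU deprotonates 24 reversibly, so the unproductive enolate between ketone and ester stays in equilibrium with the extended enolate formed at the CH2 between ketone and pyranone, whose charge is shared by the ketone oxygen, pyranone C3 and the pyranone carbonyl. C3 (the future C4a) adds to the still neutral ester carbonyl, the tetrahedral intermediate expels methoxide to give trione 25, and two enolizations turn 25 into the aromatic 5,7-diol, which makes the sequence irreversible. The closest known reaction type is the biomimetic Claisen (Dieckmann-type) cyclization of pyrone- and pyranone-masked poly-β-keto esters to acylphloroglucinol-type arenes. Ring A closes by a 6-exo-trig acyl substitution in which the enolate double bond lies outside the new ring. The two sp3 centers of 25 (C4a and C6) are transient and vanish on aromatization, so no stereocontrol is needed. The selectivity needed is carbon–carbon bond formation at C3 instead of at the exocyclic CH2 or at oxygen; the tether secures it, because only C3 closes a six-membered ring, whereas the CH2 or the ketone oxygen would give a four-membered ring and the pyranone carbonyl oxygen an eight-membered one. Because O1 is already locked in the pyranone, the chain carbon between the two carbonyl-derived carbons can only become C6, flanked by the 5- and 7-hydroxyls.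

**Step 16**
Reactants: 26 5,7-dihydroxy-3-[5-(methoxymethoxy)-2,2-dimethyl-2H-chromen-6-yl]-6-[3-methyl-3-(triethylsilyloxy)butyl]-4H-chromen-4-one
Product: 28 5,7-dihydroxy-3-(5-hydroxy-2,2-dimethyl-2H-chromen-6-yl)-6-[3-methyl-3-(triethylsilyloxy)butyl]-4H-chromen-4-one, via tris(trimethylsilyl) ether 27 (not isolated)
Conditions: Me3SiOTf (6 equiv), 2,2′-bipyridyl (9 equiv), CH2Cl2, 0 °C → rt; then H2O, rt
Reagents that add atoms: none
Why: Silyl-triflate-mediated cleavage of the aryl methoxymethyl ether; the bipyridyl-buffered silyl triflate transfers silicon to the aryl oxygen and the methoxymethyl group to the pyridine nitrogen, and water then hydrolyses the aryl silyl ethers (the ring A phenols are silylated in passing). No free Brønsted acid is present, so the tertiary silyl ether and the chromene should be untouched.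

**Step 17**
Reactants: 28 5,7-dihydroxy-3-(5-hydroxy-2,2-dimethyl-2H-chromen-6-yl)-6-[3-methyl-3-(triethylsilyloxy)butyl]-4H-chromen-4-one
Product: 29 Kanzonol T (5,7-dihydroxy-3-(5-hydroxy-2,2-dimethyl-2H-chromen-6-yl)-6-(3-hydroxy-3-methylbutyl)-4H-chromen-4-one)
Conditions: HF·pyridine, pyridine, THF, 0 °C → rt
Reagents that add atoms: none
Why: Fluoride-driven desilylation through attack at silicon, buffered by pyridine. No cation forms at the tertiary carbon, so closure to a chroman onto the neighbouring phenols is not expected.

## Compound list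

1 | cyclohexane-1,3-dione | O=C1CCCC(=O)C1 | starting material
2 | 3-methylbut-2-enal | CC(C)=CC=O | starting material
3 | 2,2-dimethyl-7,8-dihydro-2H-chromen-5(6H)-one | CC1(C)C=CC2=C(O1)CCCC2=O | intermediate
4 | 2,2-dimethyl-6-(phenylselanyl)-7,8-dihydro-2H-chromen-5(6H)-one (racemic) | CC1(C)C=CC2=C(O1)CCC([Se]c3ccccc3)C2=O | intermediate
5 | 2,2-dimethyl-2H-chromen-5-ol | CC1(C)C=Cc2c(O)cccc2O1 | intermediate
6 | 5-(methoxymethoxy)-2,2-dimethyl-2H-chromene | COCOc1cccc2OC(C)(C)C=Cc12 | intermediate
7 | [5-(methoxymethoxy)-2,2-dimethyl-2H-chromen-6-yl]lithium | [Li]c1ccc2OC(C)(C)C=Cc2c1OCOC | intermediate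
8 | 2-[5-(methoxymethoxy)-2,2-dimethyl-2H-chromen-6-yl]-4,4,5,5-tetramethyl-1,3,2-dioxaborolane | CC1(C)OB(OC1(C)C)c1ccc2OC(C)(C)C=Cc2c1OCOC | intermediate
9 | kojic acid, 5-hydroxy-2-(hydroxymethyl)-4H-pyran-4-one | OCc1cc(=O)c(O)co1 | starting material
10 | 2-(chloromethyl)-5-hydroxy-4H-pyran-4-one | ClCc1cc(=O)c(O)co1 | intermediate
11 | 5-hydroxy-2-methyl-4H-pyran-4-one | Cc1cc(=O)c(O)co1 | intermediate
12 | 6-methyl-4-oxo-4H-pyran-3-yl trifluoromethanesulfonate | Cc1cc(=O)c(OS(=O)(=O)C(F)(F)F)co1 | intermediate
13 | 5-[5-(methoxymethoxy)-2,2-dimethyl-2H-chromen-6-yl]-2-methyl-4H-pyran-4-one | Cc1cc(=O)c(-c2ccc3OC(C)(C)C=Cc3c2OCOC)co1 | intermediate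
14 | lithium 5-[5-(methoxymethoxy)-2,2-dimethyl-2H-chromen-6-yl]-2-methylidene-2H-pyran-4-olate (extended enolate of 13) | C=C1C=C(O[Li])C(-c2ccc3OC(C)(C)C=Cc3c2OCOC)=CO1 | intermediate
15 | 2-{5-[5-(methoxymethoxy)-2,2-dimethyl-2H-chromen-6-yl]-4-oxo-4H-pyran-2-yl}acetic acid | OC(=O)Cc1cc(=O)c(-c2ccc3OC(C)(C)C=Cc3c2OCOC)co1 | intermediate
16 | 3-methylbutane-1,3-diol | CC(C)(O)CCO | starting material
17 | 3-hydroxy-3-methylbutyl 4-methylbenzenesulfonate | Cc1ccc(cc1)S(=O)(=O)OCCC(C)(C)O | intermediate
18 | 3-methyl-3-(triethylsilyloxy)butyl 4-methylbenzenesulfonate | Cc1ccc(cc1)S(=O)(=O)OCCC(C)(C)O[Si](CC)(CC)CC | intermediate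
19 | dimethyl malonate | COC(=O)CC(=O)OC | starting material
20 | dimethyl 2-[3-methyl-3-(triethylsilyloxy)butyl]propanedioate | COC(=O)C(CCC(C)(C)O[Si](CC)(CC)CC)C(=O)OC | intermediate
21 | potassium 3-methoxy-2-[3-methyl-3-(triethylsilyloxy)butyl]-3-oxopropanoate (racemic) | [K+].[O-]C(=O)C(CCC(C)(C)O[Si](CC)(CC)CC)C(=O)OC | intermediate
22 | 1-(1H-imidazol-1-yl)-2-{5-[5-(methoxymethoxy)-2,2-dimethyl-2H-chromen-6-yl]-4-oxo-4H-pyran-2-yl}ethan-1-one | O=C(Cc1cc(=O)c(-c2ccc3OC(C)(C)C=Cc3c2OCOC)co1)n1ccnc1 | intermediate
23 | 2-(methoxycarbonyl)-4-{5-[5-(methoxymethoxy)-2,2-dimethyl-2H-chromen-6-yl]-4-oxo-4H-pyran-2-yl}-2-[3-methyl-3-(triethylsilyloxy)butyl]-3-oxobutanoic acid (racemic; present as its magnesium carboxylate) | COC(=O)C(CCC(C)(C)O[Si](CC)(CC)CC)(C(=O)O)C(=O)Cc1cc(=O)c(-c2ccc3OC(C)(C)C=Cc3c2OCOC)co1 | intermediate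
24 | methyl 4-{5-[5-(methoxymethoxy)-2,2-dimethyl-2H-chromen-6-yl]-4-oxo-4H-pyran-2-yl}-2-[3-methyl-3-(triethylsilyloxy)butyl]-3-oxobutanoate (racemic) | COC(=O)C(CCC(C)(C)O[Si](CC)(CC)CC)C(=O)Cc1cc(=O)c(-c2ccc3OC(C)(C)C=Cc3c2OCOC)co1 | intermediate
25 | 3-[5-(methoxymethoxy)-2,2-dimethyl-2H-chromen-6-yl]-6-[3-methyl-3-(triethylsilyloxy)butyl]-4H-chromene-4,5,7(4aH,6H)-trione (diastereomer mixture) | O=C1C=C2OC=C(-c3ccc4OC(C)(C)C=Cc4c3OCOC)C(=O)C2C(=O)C1CCC(C)(C)O[Si](CC)(CC)CC | intermediate
26 | 5,7-dihydroxy-3-[5-(methoxymethoxy)-2,2-dimethyl-2H-chromen-6-yl]-6-[3-methyl-3-(triethylsilyloxy)butyl]-4H-chromen-4-one | CC(C)(O[Si](CC)(CC)CC)CCc1c(O)cc2occ(-c3ccc4OC(C)(C)C=Cc4c3OCOC)c(=O)c2c1O | intermediate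
27 | 3-[2,2-dimethyl-5-(trimethylsilyloxy)-2H-chromen-6-yl]-6-[3-methyl-3-(triethylsilyloxy)butyl]-5,7-bis(trimethylsilyloxy)-4H-chromen-4-one | CC(C)(O[Si](CC)(CC)CC)CCc1c(O[Si](C)(C)C)cc2occ(-c3ccc4OC(C)(C)C=Cc4c3O[Si](C)(C)C)c(=O)c2c1O[Si](C)(C)C | intermediate
28 | 5,7-dihydroxy-3-(5-hydroxy-2,2-dimethyl-2H-chromen-6-yl)-6-[3-methyl-3-(triethylsilyloxy)butyl]-4H-chromen-4-one | CC(C)(O[Si](CC)(CC)CC)CCc1c(O)cc2occ(-c3ccc4OC(C)(C)C=Cc4c3O)c(=O)c2c1O | intermediate
29 | Kanzonol T, 5,7-dihydroxy-3-(5-hydroxy-2,2-dimethyl-2H-chromen-6-yl)-6-(3-hydroxy-3-methylbutyl)-4H-chromen-4-one | CC(C)(O)CCc1c(O)cc2occ(-c3ccc4c(c3O)C=CC(C)(C)O4)c(=O)c2c1O | target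

## Step count and least certain steps

Total: 17 steps. Longest linear sequence: 10 steps (steps 1, 2, 3, 4, 8, 9, 14, 15, 16, 17).

**Step 15 (key step).** The base may hold the substrate as the stabilized enolate between ketone and ester, whose ester carbon is no longer electrophilic, so that closure stalls. On forcing, the liberated methoxide may cause retro-Claisen loss of the acyl chain or conjugate opening of the pyranone at its O–CH= carbon. The fallback closes the same bond thermally without base and sets out from 15 and 18. tert-Butyl methyl malonate is alkylated with 18 (NaH, THF/DMF) to tert-butyl methyl 2-[3-methyl-3-(triethylsilyloxy)butyl]propanedioate F1. KOH (1 equiv) in MeOH cleaves only the methyl ester to give potassium 3-tert-butoxy-2-[3-methyl-3-(triethylsilyloxy)butyl]-3-oxopropanoate F2. Coupling of F2 with 15 as in step 14 gives tert-butyl 4-{5-[5-(methoxymethoxy)-2,2-dimethyl-2H-chromen-6-yl]-4-oxo-4H-pyran-2-yl}-2-[3-methyl-3-(triethylsilyloxy)butyl]-3-oxobutanoate F3. Heating F3 in toluene at 110 °C expels tert-butanol and gives the acylketene 4-{5-[5-(methoxymethoxy)-2,2-dimethyl-2H-chromen-6-yl]-4-oxo-4H-pyran-2-yl}-2-[3-methyl-3-(triethylsilyloxy)butyl]but-1-ene-1,3-dione F4. The ketene carbon is captured at pyranone C3 (six-electron closure of the dienylketene tautomer), and tautomerization brings the route back at 26.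

**Step 14.** The acylimidazole has an acidic CH2 between carbonyl and pyranone; enolization can lead to ketene formation and self-condensation. Acid 15 may lose CO2 before it is activated, and C-acylation of the α-branched magnesium malonate may be slow. The fallback avoids acid 15 and sets out from 13 and 21. Salt 21 and oxalyl chloride (cat. DMF, CH2Cl2, 0 °C; no HCl is formed from the salt) give methyl 2-(chlorocarbonyl)-5-methyl-5-(triethylsilyloxy)hexanoate F5. F5 is added at −78 °C to dienolate 14, made from 13 with LiN(SiMe3)2 (2.2 equiv). C-acylation at the exocyclic carbon, directly or through the derived ketene, returns to the route at 24.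

**Step 16.** The silyl triflate may assist ionization of the tertiary silyl ether, with capture of the cation by a neighbouring ring A oxygen, or the hindered 2′-acetal may be cleaved incompletely. The fallback exchanges the protecting group before the side chain exists and sets out from 13. HCl in MeOH at 40 °C gives 5-(5-hydroxy-2,2-dimethyl-2H-chromen-6-yl)-2-methyl-4H-pyran-4-one F6. TBSCl and imidazole in DMF give 5-[5-(tert-butyldimethylsilyloxy)-2,2-dimethyl-2H-chromen-6-yl]-2-methyl-4H-pyran-4-one F7. The conditions of steps 9, 14 and 15 then give in turn: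
- 2-{5-[5-(tert-butyldimethylsilyloxy)-2,2-dimethyl-2H-chromen-6-yl]-4-oxo-4H-pyran-2-yl}acetic acid F8;
- methyl 4-{5-[5-(tert-butyldimethylsilyloxy)-2,2-dimethyl-2H-chromen-6-yl]-4-oxo-4H-pyran-2-yl}-2-[3-methyl-3-(triethylsilyloxy)butyl]-3-oxobutanoate F9;
- 3-[5-(tert-butyldimethylsilyloxy)-2,2-dimethyl-2H-chromen-6-yl]-5,7-dihydroxy-6-[3-methyl-3-(triethylsilyloxy)butyl]-4H-chromen-4-one F10.

Bu4NF in THF removes both silyl groups from F10 in one operation and returns to the route at 29.

**Step 8.** The electron-rich ortho-alkoxy boronate may protodeboronate, and aqueous base may hydrolyse the enol triflate back to 11 or open the pyranone. The fallback is a base-free Negishi coupling that sets out from 6. Aryllithium 7, made as in step 4, is transmetalated with ZnCl2 in THF to chloro[5-(methoxymethoxy)-2,2-dimethyl-2H-chromen-6-yl]zinc F11. F11 is coupled with 12 using Pd(PPh3)4 (zerovalent palladium) in THF at 50 °C, returning to the route at 13.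

**Step 2.** The selenium by-product and H2O2 can form a peroxyseleninic acid that epoxidizes the chromene double bond, and the electron-rich phenol may be over-oxidized. The fallback is a Saegusa–Ito dehydrogenation that sets out from 3. LiN(iPr)2 and Me3SiCl give 2,2-dimethyl-5-(trimethylsilyloxy)-7,8-dihydro-2H-chromene F12. Pd(OAc)2 in MeCN converts F12 into the dienone, which tautomerizes and returns to the route at 5.

## Further compounds

F1 | step 15 | tert-butyl methyl 2-[3-methyl-3-(triethylsilyloxy)butyl]propanedioate (racemic) | COC(=O)C(CCC(C)(C)O[Si](CC)(CC)CC)C(=O)OC(C)(C)C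
F2 | step 15 | potassium 3-tert-butoxy-2-[3-methyl-3-(triethylsilyloxy)butyl]-3-oxopropanoate (racemic) | [K+].[O-]C(=O)C(CCC(C)(C)O[Si](CC)(CC)CC)C(=O)OC(C)(C)C
F3 | step 15 | tert-butyl 4-{5-[5-(methoxymethoxy)-2,2-dimethyl-2H-chromen-6-yl]-4-oxo-4H-pyran-2-yl}-2-[3-methyl-3-(triethylsilyloxy)butyl]-3-oxobutanoate (racemic) | CC(C)(C)OC(=O)C(CCC(C)(C)O[Si](CC)(CC)CC)C(=O)Cc1cc(=O)c(-c2ccc3OC(C)(C)C=Cc3c2OCOC)co1
F4 | step 15 | 4-{5-[5-(methoxymethoxy)-2,2-dimethyl-2H-chromen-6-yl]-4-oxo-4H-pyran-2-yl}-2-[3-methyl-3-(triethylsilyloxy)butyl]but-1-ene-1,3-dione | O=C=C(CCC(C)(C)O[Si](CC)(CC)CC)C(=O)Cc1cc(=O)c(-c2ccc3OC(C)(C)C=Cc3c2OCOC)co1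
F5 | step 14 | methyl 2-(chlorocarbonyl)-5-methyl-5-(triethylsilyloxy)hexanoate (racemic) | COC(=O)C(CCC(C)(C)O[Si](CC)(CC)CC)C(Cl)=O
F6 | step 16 | 5-(5-hydroxy-2,2-dimethyl-2H-chromen-6-yl)-2-methyl-4H-pyran-4-one | Cc1cc(=O)c(-c2ccc3OC(C)(C)C=Cc3c2O)co1
F7 | step 16 | 5-[5-(tert-butyldimethylsilyloxy)-2,2-dimethyl-2H-chromen-6-yl]-2-methyl-4H-pyran-4-one | Cc1cc(=O)c(-c2ccc3OC(C)(C)C=Cc3c2O[Si](C)(C)C(C)(C)C)co1
F8 | step 16 | 2-{5-[5-(tert-butyldimethylsilyloxy)-2,2-dimethyl-2H-chromen-6-yl]-4-oxo-4H-pyran-2-yl}acetic acid | OC(=O)Cc1cc(=O)c(-c2ccc3OC(C)(C)C=Cc3c2O[Si](C)(C)C(C)(C)C)co1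
F9 | step 16 | methyl 4-{5-[5-(tert-butyldimethylsilyloxy)-2,2-dimethyl-2H-chromen-6-yl]-4-oxo-4H-pyran-2-yl}-2-[3-methyl-3-(triethylsilyloxy)butyl]-3-oxobutanoate (racemic) | COC(=O)C(CCC(C)(C)O[Si](CC)(CC)CC)C(=O)Cc1cc(=O)c(-c2ccc3OC(C)(C)C=Cc3c2O[Si](C)(C)C(C)(C)C)co1
F10 | step 16 | 3-[5-(tert-butyldimethylsilyloxy)-2,2-dimethyl-2H-chromen-6-yl]-5,7-dihydroxy-6-[3-methyl-3-(triethylsilyloxy)butyl]-4H-chromen-4-one | CC(C)(O[Si](CC)(CC)CC)CCc1c(O)cc2occ(-c3ccc4OC(C)(C)C=Cc4c3O[Si](C)(C)C(C)(C)C)c(=O)c2c1O
F11 | step 8 | chloro[5-(methoxymethoxy)-2,2-dimethyl-2H-chromen-6-yl]zinc | Cl[Zn]c1ccc2OC(C)(C)C=Cc2c1OCOC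
F12 | step 2 | 2,2-dimethyl-5-(trimethylsilyloxy)-7,8-dihydro-2H-chromene | CC1(C)C=CC2=C(O1)CCC=C2O[Si](C)(C)C
A1 | alternative 1 | 4-[3-(tert-butyldimethylsilyloxy)-3-methylbutyl]-3-ethoxy-5-(triisopropylsilyloxy)phenol | CCOc1cc(O)cc(O[Si](C(C)C)(C(C)C)C(C)C)c1CCC(C)(C)O[Si](C)(C)C(C)(C)C
A2 | alternative 1 | 2-[3-(tert-butyldimethylsilyloxy)-3-methylbutyl]-3-ethoxycyclobut-2-en-1-one | CCOC1=C(CCC(C)(C)O[Si](C)(C)C(C)(C)C)C(=O)C1
A3 | alternative 1 | (ethynyloxy)triisopropylsilane | C#CO[Si](C(C)C)(C(C)C)C(C)C
A4 | alternative 2 | Kanzonol T 5,7,2′-tris(methoxymethyl) ether | CC(C)(O)CCc1c(OCOC)cc2occ(-c3ccc4OC(C)(C)C=Cc4c3OCOC)c(=O)c2c1OCOC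
A5 | alternative 2 | 1-[2-hydroxy-5-(3-hydroxy-3-methylbutyl)-4,6-bis(methoxymethoxy)phenyl]-2-[4-hydroxy-2-(methoxymethoxy)-3-(3-methylbut-2-en-1-yl)phenyl]prop-2-en-1-one | C=C(C(=O)c1c(O)cc(OCOC)c(CCC(C)(C)O)c1OCOC)c1ccc(O)c(CC=C(C)C)c1OCOC
A6 | alternative 3 | 3-(2,2-dimethyl-5-oxo-5,6,7,8-tetrahydro-2H-chromen-6-yl)-6-(3-hydroxy-3-methylbutyl)-5,7-bis(methoxymethoxy)chroman-4-one (mixture of diastereomers) | CC(C)(O)CCc1c(OCOC)cc2OCC(C3CCC4=C(C=CC(C)(C)O4)C3=O)C(=O)c2c1OCOC
A7 | alternative 3 | 2-{2-[2,2-dimethyl-5-oxo-7,8-dihydro-2H-chromen-6(5H)-ylidene]ethoxy}-5-(3-hydroxy-3-methylbutyl)-4,6-bis(methoxymethoxy)benzaldehyde | CC(C)(O)CCc1c(OCOC)cc(OCC=C2CCC3=C(C=CC(C)(C)O3)C2=O)c(C=O)c1OCOC
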